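Ring B is disconnected across C1'–C2' and C3'–C4'. Its prenyl group sits on C2', squeezed between C1' (bonded to benzofuran C2) and the oxygenated C3'. This C2'/C3' pair maps onto the central carbon and one ester carbon of a prenylmalonate, while C1', C6', C5' and C4' come from a 4-(benzofuran-2-yl)but-3-en-2-one. A Michael–Claisen annulation therefore forms both bonds and the six-membered ring in one operation, as a cyclohexane-1,3-dione that is aromatised late. The precursor is the E-enone on a 7-(1,1-dimethylallyl)-4,6-bis(methoxymethoxy)benzofuran, prepared from phloroglucinol by a trapped aryl Claisen rearrangement, ortho-formylation and furan annulation.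

Key step: step 9

Remark: the malonate ester groups are spectators in the ring closure, so allyl esters are used in place of ethyl esters; the quaternary ester that survives the annulation then directs the enol ether to O5' and is later removed with zerovalent palladium under neutral conditions.

Abbreviations: BF = 4,6-bis(methoxymethoxy)-7-(2-methylbut-3-en-2-yl)-1-benzofuran-2-yl; MOM = methoxymethyl; primed locants refer to ring B (C1' on benzofuran C2). Chiral intermediates are racemic and drawn as one enantiomer.

**Route**

Step 1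
Reactants: 1 phloroglucinol
Product: 2 3,5-bis(methoxymethoxy)phenol
Conditions: MOMCl (2.0 equiv), i-Pr2NEt, DMF, 0 °C to rt
Reagents that add atoms: chloromethyl methyl ether (MOMCl), COCCl
Why: Williamson-type O-alkylation of the phenoxide by the α-chloro ether; the three hydroxyls are equivalent, so the two-fold protection rests on stoichiometry, and the mono- and tris-ethers are separated by chromatography and recycled.

Step 2
Reactants: 2 3,5-bis(methoxymethoxy)phenol; 3 prenyl bromide
Product: 4 1,3-bis(methoxymethoxy)-5-[(3-methylbut-2-en-1-yl)oxy]benzene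
Conditions: K2CO3, acetone, reflux
Reagents that add atoms: none
Why: Williamson ether synthesis; the potassium phenoxide in acetone should alkylate on oxygen at the primary allylic carbon (SN2) and not on carbon.

Step 3
Reactants: 4 1,3-bis(methoxymethoxy)-5-[(3-methylbut-2-en-1-yl)oxy]benzene
Product: 6 3,5-bis(methoxymethoxy)-2-(2-methylbut-3-en-2-yl)phenol, via aryl acetate 5 (not isolated)
Conditions: Ac2O, NaOAc, PhNEt2, 185 °C; then K2CO3, MeOH, rt
Reagents that add atoms: none
Why: Aromatic Claisen [3,3] rearrangement to either of the two equivalent ortho carbons gives the ortho-dienone carrying the 1,1-dimethylallyl group, whose acetate-assisted enolisation and O-acetylation should outrun the Cope shift to the para carbon; methanolysis of the acetate then frees the phenol.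

Step 4
Reactants: 6 3,5-bis(methoxymethoxy)-2-(2-methylbut-3-en-2-yl)phenol
Product: 7 2-hydroxy-4,6-bis(methoxymethoxy)-3-(2-methylbut-3-en-2-yl)benzaldehyde
Conditions: MgCl2, Et3N, (CH2O)n, MeCN, reflux
Reagents that add atoms: paraformaldehyde (as formaldehyde), C=O
Why: Magnesium-phenoxide-directed ortho-formylation (Casnati–Skattebøl): formaldehyde bound to magnesium is delivered only to the one free position ortho to the hydroxyl, a second formaldehyde oxidises the benzylic alkoxide by hydride transfer, and the amine-buffered medium should spare the MOM acetals.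

Step 5
Reactants: 7 2-hydroxy-4,6-bis(methoxymethoxy)-3-(2-methylbut-3-en-2-yl)benzaldehyde; 8 ethyl bromoacetate
Product: 10 ethyl 4,6-bis(methoxymethoxy)-7-(2-methylbut-3-en-2-yl)-1-benzofuran-2-carboxylate, via aryloxyacetate 9 (not isolated)
Conditions: K2CO3, DMF, 60 °C then 110 °C
Reagents that add atoms: none
Why: O-alkylation of the phenoxide followed by intramolecular aldol condensation of the acetate methylene onto the ortho formyl group and dehydration (Rap–Stoermer-type benzofuran annulation), driven by formation of the aromatic furan.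

Step 6
Reactants: 10 ethyl 4,6-bis(methoxymethoxy)-7-(2-methylbut-3-en-2-yl)-1-benzofuran-2-carboxylate
Product: 11 [4,6-bis(methoxymethoxy)-7-(2-methylbut-3-en-2-yl)-1-benzofuran-2-yl]methanol
Conditions: LiAlH4, THF, 0 °C
Reagents that add atoms: none
Why: Hydride reduction of the ester to the primary alcohol; MOM ethers and isolated alkenes are inert to LiAlH4.

Step 7
Reactants: 11 [4,6-bis(methoxymethoxy)-7-(2-methylbut-3-en-2-yl)-1-benzofuran-2-yl]methanol; 12 (acetylmethylene)triphenylphosphorane
Product: 14 (E)-4-[4,6-bis(methoxymethoxy)-7-(2-methylbut-3-en-2-yl)-1-benzofuran-2-yl]but-3-en-2-one, via benzofuran-2-carbaldehyde 13 (not isolated)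
Conditions: MnO2 (10 equiv), toluene, 80 °C
Reagents that add atoms: none
Why: MnO2 oxidises the activated furylmethyl alcohol, and the stabilised ylide already in the flask converts the aldehyde as it forms into the enone (tandem oxidation–Wittig olefination), the stabilised ylide giving the E alkene.

Step 8
Reactants: 15 diallyl malonate; 3 prenyl bromide
Product: 16 diallyl 2-(3-methylbut-2-en-1-yl)malonate
Conditions: NaH, THF, 0 °C to rt (15 in excess)
Reagents that add atoms: none
Why: SN2 alkylation of the sodium malonate (malonic ester synthesis); an excess of the malonate should suppress dialkylation.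

Step 9
Reactants: 14 (E)-4-[4,6-bis(methoxymethoxy)-7-(2-methylbut-3-en-2-yl)-1-benzofuran-2-yl]but-3-en-2-one; 16 diallyl 2-(3-methylbut-2-en-1-yl)malonate
Product: 18 allyl 6-BF-1-(3-methylbut-2-en-1-yl)-2,4-dioxocyclohexane-1-carboxylate (racemic; prenyl trans to BF), via Michael adduct 17 (not isolated)
Conditions: NaH (1.3 equiv), allyl alcohol (5 equiv), THF, 0 °C to reflux; AcOH
Reagents that add atoms: none
Why: Sodium allyloxide generates the prenylmalonate carbanion, which adds reversibly in a 1,4-sense to the enone β-carbon (C1'–C2'); after proton exchange the methyl-side enolate of the adduct attacks one of the two ester carbonyls (C4'–C3') and expels allyloxide. The closest known reaction type is the Michael–Claisen annulation of malonates with 4-arylbut-3-en-2-ones to 5-arylcyclohexane-1,3-diones, here with the more hindered 2-alkylmalonate donor. Ring B closes in a 6-(enolendo)-exo-trig Claisen (Dieckmann-like) step, the only cyclisation open to the adduct because the alternative C6' enolate could form only a four-membered ring. C1' is set in the conjugate addition (racemic) and C2' in the ring closure by the choice between the two diastereotopic esters, a chair-like transition state with the benzofuranyl and prenyl groups equatorial favouring the trans isomer; both centres vanish on aromatisation, so the diastereomer ratio is immaterial. The step needs 1,4- over 1,2-addition and a forward equilibrium despite crowding at C2': the soft, doubly stabilised carbanion should secure the former and irreversible deprotonation of the product dione at C4' the latter, while matching the alkoxide to the allyl esters makes any transesterification degenerate.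

Step 10
Reactants: 18 allyl 6-BF-1-(3-methylbut-2-en-1-yl)-2,4-dioxocyclohexane-1-carboxylate
Product: 19 allyl 6-BF-4-(methoxymethoxy)-1-(3-methylbut-2-en-1-yl)-2-oxocyclohex-3-ene-1-carboxylate (racemic; prenyl trans to BF)
Conditions: MOMCl (1.2 equiv), i-Pr2NEt, CH2Cl2, 0 °C
Reagents that add atoms: chloromethyl methyl ether (MOMCl), COCCl
Why: O-alkylation of the 1,3-dione enolate by a hard electrophile (vinylogous ester formation) should occur at O5', the oxygen remote from the quaternary C2', which tells O5' and O3' apart; the two stereocentres are untouched.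

Step 11
Reactants: 19 allyl 6-BF-4-(methoxymethoxy)-1-(3-methylbut-2-en-1-yl)-2-oxocyclohex-3-ene-1-carboxylate
Product: 20 5-BF-3-(methoxymethoxy)-6-(3-methylbut-2-en-1-yl)cyclohex-2-en-1-one (racemic; prenyl trans to BF)
Conditions: Pd(OAc)2 (5 mol %), PPh3, HCO2H, Et3N, THF, 40 °C
Reagents that add atoms: none
Why: Tsuji decarboxylation–hydrogenolysis of an allyl β-keto ester: zerovalent palladium formed in the flask ionises the allyl ester, the β-keto carboxylate loses CO2 and formate reduces the allyl unit to propene under neutral conditions that spare the MOM groups; C2' is set by protonation and, being epimerisable, should settle as the trans isomer.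

Step 12
Reactants: 20 5-BF-3-(methoxymethoxy)-6-(3-methylbut-2-en-1-yl)cyclohex-2-en-1-one
Product: 22 3-BF-5-(methoxymethoxy)-2-(3-methylbut-2-en-1-yl)phenol, via selenide 21 (not isolated)
Conditions: LiN(i-Pr)2 (1.2 equiv), THF, −78 °C; PhSeCl (1.05 equiv), −78 °C; then 30% H2O2, pyridine, CH2Cl2, 0 °C to rt
Reagents that add atoms: none
Why: Kinetic deprotonation of the vinylogous ester at the α' carbon C2' (Stork–Danheiser regiochemistry) and selenenylation anti to the benzofuranyl group place selenium cis to the C1' hydrogen, so that oxidation and syn-elimination of the selenoxide into the ring give the cross-conjugated dienone, which tautomerises to the C3' phenol.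

Step 13
Reactants: 22 3-BF-5-(methoxymethoxy)-2-(3-methylbut-2-en-1-yl)phenol
Product: 23 2-[3-methoxy-5-(methoxymethoxy)-2-(3-methylbut-2-en-1-yl)phenyl]-4,6-bis(methoxymethoxy)-7-(2-methylbut-3-en-2-yl)-1-benzofuran
Conditions: MeI, K2CO3, DMF, rt
Reagents that add atoms: iodomethane (MeI), CI
Why: Williamson methylation of the only free phenol, O3', all other oxygens being masked as MOM ethers.

Step 14
Reactants: 23 2-[3-methoxy-5-(methoxymethoxy)-2-(3-methylbut-2-en-1-yl)phenyl]-4,6-bis(methoxymethoxy)-7-(2-methylbut-3-en-2-yl)-1-benzofuran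
Product: 24 2-[5-hydroxy-3-methoxy-2-(3-methylbut-2-en-1-yl)phenyl]-7-(2-methylbut-3-en-2-yl)-1-benzofuran-4,6-diol (CNP0169501.0)
Conditions: HCl (about 1.5 M in MeOH), 40 °C
Reagents that add atoms: none
Why: Acid-catalysed acetal exchange transfers the three MOM groups to methanol; the prenyl group has no free ortho hydroxyl (O3' is methylated) and the vinyl group of the 1,1-dimethylallyl unit would have to form a secondary cation, so mild acid should leave both alkenes alone.

**Compound list**

1 | phloroglucinol | Oc1cc(O)cc(O)c1 | starting material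
2 | 3,5-bis(methoxymethoxy)phenol | COCOc1cc(O)cc(OCOC)c1 | intermediate
3 | prenyl bromide (1-bromo-3-methylbut-2-ene) | CC(C)=CCBr | starting material
4 | 1,3-bis(methoxymethoxy)-5-[(3-methylbut-2-en-1-yl)oxy]benzene | COCOc1cc(OCC=C(C)C)cc(OCOC)c1 | intermediate
5 | 3,5-bis(methoxymethoxy)-2-(2-methylbut-3-en-2-yl)phenyl acetate | CC(=O)Oc1cc(OCOC)cc(OCOC)c1C(C)(C)C=C | intermediate (not isolated)
6 | 3,5-bis(methoxymethoxy)-2-(2-methylbut-3-en-2-yl)phenol | Oc1cc(OCOC)cc(OCOC)c1C(C)(C)C=C | intermediate
7 | 2-hydroxy-4,6-bis(methoxymethoxy)-3-(2-methylbut-3-en-2-yl)benzaldehyde | O=Cc1c(O)c(C(C)(C)C=C)c(OCOC)cc1OCOC | intermediate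
8 | ethyl bromoacetate | CCOC(=O)CBr | starting material
9 | ethyl 2-[2-formyl-3,5-bis(methoxymethoxy)-6-(2-methylbut-3-en-2-yl)phenoxy]acetate | CCOC(=O)COc1c(C=O)c(OCOC)cc(OCOC)c1C(C)(C)C=C | intermediate (not isolated)
10 | ethyl 4,6-bis(methoxymethoxy)-7-(2-methylbut-3-en-2-yl)-1-benzofuran-2-carboxylate | CCOC(=O)c1cc2c(OCOC)cc(OCOC)c(C(C)(C)C=C)c2o1 | intermediate
11 | [4,6-bis(methoxymethoxy)-7-(2-methylbut-3-en-2-yl)-1-benzofuran-2-yl]methanol | OCc1cc2c(OCOC)cc(OCOC)c(C(C)(C)C=C)c2o1 | intermediate
12 | (acetylmethylene)triphenylphosphorane | CC(=O)C=P(c1ccccc1)(c1ccccc1)c1ccccc1 | starting material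
13 | 4,6-bis(methoxymethoxy)-7-(2-methylbut-3-en-2-yl)-1-benzofuran-2-carbaldehyde | O=Cc1cc2c(OCOC)cc(OCOC)c(C(C)(C)C=C)c2o1 | intermediate (not isolated)
14 | (E)-4-[4,6-bis(methoxymethoxy)-7-(2-methylbut-3-en-2-yl)-1-benzofuran-2-yl]but-3-en-2-one | C=CC(C)(C)c1c(OCOC)cc(OCOC)c2cc(/C=C/C(C)=O)oc12 | intermediate (key-step precursor)
15 | diallyl malonate | C=CCOC(=O)CC(=O)OCC=C | starting material
16 | diallyl 2-(3-methylbut-2-en-1-yl)malonate | C=CCOC(=O)C(CC=C(C)C)C(=O)OCC=C | intermediate (key-step precursor)
17 | diallyl 2-(1-BF-3-oxobutyl)-2-(3-methylbut-2-en-1-yl)malonate (racemic) | C=CCOC(=O)C(CC=C(C)C)(C(=O)OCC=C)C(CC(C)=O)c1cc2c(OCOC)cc(OCOC)c(C(C)(C)C=C)c2o1 | intermediate (not isolated)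
18 | allyl 6-BF-1-(3-methylbut-2-en-1-yl)-2,4-dioxocyclohexane-1-carboxylate (racemic; prenyl trans to BF) | C=CCOC(=O)[C@]1(CC=C(C)C)C(=O)CC(=O)C[C@@H]1c1cc2c(OCOC)cc(OCOC)c(C(C)(C)C=C)c2o1 | intermediate (key-step product)
19 | allyl 6-BF-4-(methoxymethoxy)-1-(3-methylbut-2-en-1-yl)-2-oxocyclohex-3-ene-1-carboxylate (racemic; prenyl trans to BF) | C=CCOC(=O)[C@]1(CC=C(C)C)C(=O)C=C(OCOC)C[C@@H]1c1cc2c(OCOC)cc(OCOC)c(C(C)(C)C=C)c2o1 | intermediate
20 | 5-BF-3-(methoxymethoxy)-6-(3-methylbut-2-en-1-yl)cyclohex-2-en-1-one (racemic; prenyl trans to BF) | CC(C)=CC[C@H]1C(=O)C=C(OCOC)C[C@@H]1c1cc2c(OCOC)cc(OCOC)c(C(C)(C)C=C)c2o1 | intermediate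
21 | 5-BF-3-(methoxymethoxy)-6-(3-methylbut-2-en-1-yl)-6-(phenylselanyl)cyclohex-2-en-1-one (racemic; selenium trans to BF) | CC(C)=CC[C@]1([Se]c3ccccc3)C(=O)C=C(OCOC)C[C@@H]1c1cc2c(OCOC)cc(OCOC)c(C(C)(C)C=C)c2o1 | intermediate (not isolated)
22 | 3-BF-5-(methoxymethoxy)-2-(3-methylbut-2-en-1-yl)phenol | CC(C)=CCc1c(O)cc(OCOC)cc1-c1cc2c(OCOC)cc(OCOC)c(C(C)(C)C=C)c2o1 | intermediate
23 | 2-[3-methoxy-5-(methoxymethoxy)-2-(3-methylbut-2-en-1-yl)phenyl]-4,6-bis(methoxymethoxy)-7-(2-methylbut-3-en-2-yl)-1-benzofuran | CC(C)=CCc1c(OC)cc(OCOC)cc1-c1cc2c(OCOC)cc(OCOC)c(C(C)(C)C=C)c2o1 | intermediate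
24 | 2-[5-hydroxy-3-methoxy-2-(3-methylbut-2-en-1-yl)phenyl]-7-(2-methylbut-3-en-2-yl)-1-benzofuran-4,6-diol | C=CC(C)(C)c1c(O)cc(O)c2cc(-c3cc(O)cc(OC)c3CC=C(C)C)oc12 | target

**Step count and risks**

Total step count: 14. Longest linear sequence: 13 steps (steps 1–7 and 9–14); step 8 is a one-step side branch.

Steps most likely to fail:

1. Step 9 (key step). The conjugate addition may not go forward: the tertiary carbanion is hindered, the adduct can revert to its components, and the enone may condense with itself instead. Fallback: setting out from 14 and 15, the same annulation is run with the unsubstituted diallyl malonate 15 (NaH, allyl alcohol, THF, reflux), the unhindered and well-precedented case. This should give allyl 6-BF-2,4-dioxocyclohexane-1-carboxylate F1. The prenyl group is then introduced by alkylating the dianion of F1 (LiN(i-Pr)2, 2.2 equiv, THF, −78 to 0 °C) with prenyl bromide 3 at C2', the carbon deprotonated last and therefore the most nucleophilic, anti to the benzofuranyl group. This comes back to the route at 18.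

2. Step 12. Deprotonation may occur at C6' instead of the hindered C2', the selenoxide may eliminate toward the prenyl CH2 instead of into the ring, and electrophilic selenium may add to the alkenes. Fallback: setting out from 20, enolisation and silylation (LiN(i-Pr)2, TMSCl, THF, −78 °C) should give 2-[5-(methoxymethoxy)-2-(3-methylbut-2-en-1-yl)-3-(trimethylsilyloxy)cyclohexa-2,4-dien-1-yl]-4,6-bis(methoxymethoxy)-7-(2-methylbut-3-en-2-yl)-1-benzofuran F2. DDQ (1.05 equiv, 2,6-lutidine, CH2Cl2, 0 °C) should then abstract hydride from C1', giving a cation stabilised by both ring oxygens, which loses the C6' proton. Aqueous work-up cleaves the aryl silyl ether and returns to the route at 22. The regioisomeric diene from C6' deprotonation would be oxidised to the same arene, and the prenyl CH2 is never adjacent to a cationic carbon, so the direction of elimination no longer matters.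

3. Step 3. The ortho-dienone may undergo a Cope shift of the allyl unit to the para carbon before it enolises, which would give the linear 4-prenyl phenol, or the prenyl ether may simply be cleaved. Fallback: setting out from 2, the tertiary allyl group is installed by cross-coupling instead of by rearrangement. Magnesium-mediated ortho-formylation of 2 (MgCl2, Et3N, (CH2O)n, MeCN, reflux) should give 2-hydroxy-4,6-bis(methoxymethoxy)benzaldehyde F3. Annulation with ethyl bromoacetate 8 (K2CO3, DMF, 110 °C) should give ethyl 4,6-bis(methoxymethoxy)-1-benzofuran-2-carboxylate F4. Bromination (NBS, MeCN, 0 °C) at C7, the position activated by three oxygens and less hindered than C5, should give ethyl 7-bromo-4,6-bis(methoxymethoxy)-1-benzofuran-2-carboxylate F5. A ligand-controlled γ-selective Suzuki–Miyaura coupling with prenylboronic acid pinacol ester (Pd(OAc)2, bulky biaryl dialkylphosphine, K3PO4, THF/H2O, 40 °C) then delivers the branched 1,1-dimethylallyl group and comes back to the route at 10.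

**Further compounds**

F1 | step 9 | allyl 6-BF-2,4-dioxocyclohexane-1-carboxylate (racemic; ester trans to BF) | C=CCOC(=O)[C@H]1C(=O)CC(=O)C[C@@H]1c1cc2c(OCOC)cc(OCOC)c(C(C)(C)C=C)c2o1
F2 | step 12 | 2-[5-(methoxymethoxy)-2-(3-methylbut-2-en-1-yl)-3-(trimethylsilyloxy)cyclohexa-2,4-dien-1-yl]-4,6-bis(methoxymethoxy)-7-(2-methylbut-3-en-2-yl)-1-benzofuran (racemic) | CC(C)=CCC1=C(O[Si](C)(C)C)C=C(OCOC)CC1c1cc2c(OCOC)cc(OCOC)c(C(C)(C)C=C)c2o1
F3 | step 3 | 2-hydroxy-4,6-bis(methoxymethoxy)benzaldehyde | COCOc1cc(O)c(C=O)c(OCOC)c1
F4 | step 3 | ethyl 4,6-bis(methoxymethoxy)-1-benzofuran-2-carboxylate | CCOC(=O)c1cc2c(OCOC)cc(OCOC)cc2o1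
F5 | step 3 | ethyl 7-bromo-4,6-bis(methoxymethoxy)-1-benzofuran-2-carboxylate | CCOC(=O)c1cc2c(OCOC)cc(OCOC)c(Br)c2o1
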